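**Plan**
- Retrosynthesis: the C8 acetate comes from a C8–B bond and the lactone C12–O6 bond is opened. The ring bonds C8–C9 and C6–C7 are then cut together, the vinyl group and O6 are re-tied as a 2-(bromomethyl)oxolane acetal, fragment A goes back to an Ireland–Claisen rearrangement (C5–C10) and fragment B to a pyruvate alkynylation.
- Enabling feature: C7 is flanked by the oxygen-bearing carbons C6 and C8, and C9 is a CH2 on the quaternary C10. An (E)-alkenylboronate C8=C7 can therefore take a C6 oxocarbenium ion at C7 and receive C9 from boron at C8. O6 and the vinyl group on C10 are cis-1,3 on the cyclohexane, so they can first be tied in an oxolane (from an iodolactone) that holds C6 at the aldehyde level and masks the vinyl group.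
- Forward: acyclic fragment A → iodolactone → bromo/iodo methyl acetal; fragment B is the alkenylboronate with the angelate already in place. The key step joins them and closes the carbocycle through a seven-membered borate that contracts to the six-membered ring (a 6-oxabicyclo[3.2.1]octane). Zinc then unties the oxolane to vinyl + O6–H, which closes the cis γ-lactone; C–B → C–OH → OAc.
- Stereochemistry: C5/C10 from the chair Ireland–Claisen under a chiral boron controller; C11 from a catalytic asymmetric alkynylation; C6 and C7 from the tethered bicyclic closure; C8 from the E-alkene geometry and stereoretentive shift and oxidation; the Z angelate from angelic anhydride.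

Key step: step 12

Locants used below are those of the elemane skeleton: C10 quaternary carbon (CH3, vinyl C1=C2), C9 ring CH2, C8 CH–OAc, C7 ring-fusion CH, C6 CH–O, C5 CH(isopropenyl), C11 oxygenated quaternary carbon, C12 lactone carbonyl.
Assumption: the enantiomer of the boron controller (step 3) is the one that gives the drawn configuration, and the antipode is used if the sense of induction proves opposite. The enantiomer of the amino alcohol ligand (step 9) is chosen so that (2S)-15 is formed.
Assumption: C1 of 6 should form mainly as drawn (iodomethyl trans to the silyloxymethyl arm); the minor epimer can be returned to 5 with zinc.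

**Route**

Step 1
Reactants: 1 2-methyl-2-vinyloxirane; 2 3-methylbut-3-enoic acid
Product: 3 (2E)-4-hydroxy-3-methylbut-2-en-1-yl 3-methylbut-3-enoate
Conditions: Pd(PPh3)4 (cat.), THF, 0 °C → rt
Reagents that add atoms: none
Why: Tsuji–Trost opening of the vinyl epoxide; zerovalent palladium ionizes 1 to a π-allyl alkoxide that deprotonates 2, and the carboxylate attacks the unsubstituted allyl terminus (1,4-addition) to give the E trisubstituted alkene whose geometry later fixes C10.

Step 2
Reactants: 3
Product: 4 (2E)-4-[(tert-butyldimethylsilyl)oxy]-3-methylbut-2-en-1-yl 3-methylbut-3-enoate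
Conditions: TBSCl, imidazole, DMF, 0 °C → rt
Reagents that add atoms: tert-butyldimethylsilyl chloride, CC(C)(C)[Si](C)(C)Cl
Why: Standard silylation of the primary allylic alcohol, needed because the boron reagent of step 3 does not tolerate a free hydroxyl.

Step 3
Reactants: 4
Product: 5 (2R,3R)-3-{[(tert-butyldimethylsilyl)oxy]methyl}-3-methyl-2-(prop-1-en-2-yl)pent-4-enoic acid
Conditions: (S,S)-2-bromo-1,3-bis{[3,5-bis(trifluoromethyl)phenyl]sulfonyl}-4,5-diphenyl-1,3,2-diazaborolidine (1.1 equiv), Et3N, toluene/hexane, −78 °C → 4 °C; aqueous work-up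
Reagents that add atoms: none
Why: Enantioselective Ireland–Claisen rearrangement through a chair transition state; the E allyl unit and the boron enolate with isopropenyl trans to O–B set the C5/C10 relative configuration, and the C2-symmetric controller selects the enolate face and so the absolute configuration.

Step 4
Reactants: 5
Product: 6 (3R,4R,5S)-4-{[(tert-butyldimethylsilyl)oxy]methyl}-5-(iodomethyl)-4-methyl-3-(prop-1-en-2-yl)oxolan-2-one
Conditions: I2, NaHCO3, MeCN, 0 °C, dark
Reagents that add atoms: iodine, II
Why: Iodolactonization; the reversibly formed iodonium ion of the vinyl group is captured 5-exo by the carboxylate, whereas the isopropenyl group could only close a four-membered ring, and C1 should form with the iodomethyl group trans to the bulkier arm on C10.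

Step 5
Reactants: 6
Product: 7 (3R,4R,5S)-4-(hydroxymethyl)-5-(iodomethyl)-4-methyl-3-(prop-1-en-2-yl)oxolan-2-one
Conditions: HF·pyridine, pyridine, THF, 0 °C → rt
Reagents that add atoms: none
Why: Fluoride cleavage of the silyl ether under mildly acidic conditions, which avoid translactonization and epimerization at the lactone α-carbon C5.

Step 6
Reactants: 7
Product: 8 (3R,4S,5S)-4,5-bis(iodomethyl)-4-methyl-3-(prop-1-en-2-yl)oxolan-2-one
Conditions: PPh3, I2, imidazole, toluene, rt then 80 °C
Reagents that add atoms: iodine, II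
Why: Appel-type (Garegg–Samuelsson) iodination; the oxyphosphonium salt forms at rt and the slow displacement at the neopentyl carbon C9 is driven by heating.

Step 7
Reactants: 8
Product: 9 (3R,4S,5S)-5-(bromomethyl)-4-(iodomethyl)-4-methyl-3-(prop-1-en-2-yl)oxolan-2-one
Conditions: LiBr (excess), DMF, 60 °C
Reagents that add atoms: lithium bromide, [Li+].[Br-]
Why: Finkelstein-type halide exchange by SN2, which reaches only the non-neopentyl iodide at C2; the bromide should survive the later iodine–lithium exchange at C9 and still serve the zinc elimination of step 13.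

Step 8
Reactants: 9
Product: 11 (2S,3S,4R)-2-(bromomethyl)-3-(iodomethyl)-5-methoxy-3-methyl-4-(prop-1-en-2-yl)oxolane (both anomers), via lactol 10 (not isolated)
Conditions: i-Bu2AlH, CH2Cl2, −78 °C; then MeOH, PPTS, rt
Reagents that add atoms: methanol, CO
Why: Partial reduction of the lactone to the lactol and Fischer-type acetalization put C6 at the aldehyde level as a cyclic acetal; both anomers give the same oxocarbenium ion in step 12.

Step 9
Reactants: 12 methyl pyruvate; 13 ethynyltrimethylsilane
Product: 15 methyl (2S)-2-hydroxy-2-methylbut-3-ynoate, via silylated alkynol 14 (not isolated)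
Conditions: Zn(OTf)2, the appropriate enantiomer of threo-2-(dimethylamino)-1-(4-nitrophenyl)-3-[(tert-butyldimethylsilyl)oxy]propan-1-ol, Et3N, toluene, rt; then K2CO3, MeOH, 0 °C
Reagents that add atoms: none
Why: Catalytic enantioselective addition of a zinc acetylide to the α-keto ester; the amino alcohol ligand selects the ketone face and sets C11, and the C-silyl group is then removed by methanolysis.

Step 10
Reactants: 15; 16 angelic anhydride [(2Z)-2-methylbut-2-enoic anhydride]
Product: 17 methyl (2S)-2-methyl-2-{[(2Z)-2-methylbut-2-enoyl]oxy}but-3-ynoate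
Conditions: LiN(SiMe3)2, THF, −78 °C; then 16, −78 → 0 °C
Reagents that add atoms: none
Why: Acylation of the lithium alkoxide of the tertiary alcohol by the anhydride at low temperature, a mode of angeloylation that should not isomerize the Z enoate to the tiglate.

Step 11
Reactants: 17
Product: 18 methyl (2S,3E)-2-methyl-2-{[(2Z)-2-methylbut-2-enoyl]oxy}-4-(4,4,5,5-tetramethyl-1,3,2-dioxaborolan-2-yl)but-3-enoate
Conditions: pinacolborane, Cp2Zr(H)Cl (cat.), Et3N (cat.), CH2Cl2, 40 °C
Reagents that add atoms: pinacolborane, CC1(C)OBOC1(C)C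
Why: Zirconium-catalyzed hydroboration of the terminal alkyne; syn addition with boron at the terminal carbon gives the E alkenylboronate, and the hindered conjugated angelate is left alone.

Step 12
Reactants: 11; 18
Product: 21 methyl (2S)-2-[7-(bromomethyl)-1-methyl-8-(prop-1-en-2-yl)-3-(4,4,5,5-tetramethyl-1,3,2-dioxaborolan-2-yl)-6-oxabicyclo[3.2.1]octan-4-yl]-2-{[(2Z)-2-methylbut-2-enoyl]oxy}propanoate (O6 and C1 bridge cis-diaxial on the carbocycle, bromomethyl exo, side chain and boron equatorial and trans), via alkyllithium 19 (not isolated), via lithium boronate complex 20 (not isolated)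
Conditions: t-BuLi (2 equiv), Et2O/pentane, −78 °C; 18, THF, −78 °C; then Me3SiOTf, −78 → −40 °C
Reagents that add atoms: none
Why: Proposed new method: iodine–lithium exchange at the neopentyl iodide (bromide and acetal inert at −78 °C) gives 19, which adds to the boron of 18 to give the tetracoordinate alkenyl(alkyl)boronate 20; Me3SiOTf then ionizes the anomeric methoxy group, the electron-rich alkene carbon C7 attacks the oxocarbenium carbon C6, and the positive charge building at C8 next to boron is quenched by 1,2-shift of C9 from boron to C8, leaving boron as an exocyclic pinacol boronate. The closest known reaction type is the electrophile-induced 1,2-metalate rearrangement of alkenylboronate complexes with carbon electrophiles (Zweifel-type three-component coupling, coupling of vinylborates with aldehydes to 1,3-diol precursors); new is that the electrophile and the migrating carbon sit on one chain, which makes the event an annulation and forces both new bonds onto the same face of the alkene instead of the usual anti course. Ring closures: the C6–C7 bond closes a seven-membered borate ring (C6, C5, C10, C9, B, C8, C7; endo with respect to the alkene, attack on a cyclic oxocarbenium ion), and the C9–C8 bond contracts it to the cyclohexane (three-centre shift with retention at C9), giving the 6-oxabicyclo[3.2.1]octane. Stereocentres: C6 is set by the tether, since C7 can reach C6 only on the oxolane face that carries the C9 arm; C7 is set by the isopropenyl group on the one-carbon bridge, which leaves only the equatorial position for the bulky C11 group; C8 follows from the E geometry of 18 and the same-face delivery (C11 and boron trans); C11 is untouched. The step needs attack at C7 with migration rather than ipso transfer of the alkenyl group, proton loss from the oxocarbenium ion or migration of a pinacol oxygen, and this is secured by C9 being the only carbon ligand able to migrate, by the intramolecular closure at low temperature and by the masked vinyl group.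

Step 13
Reactants: 21
Product: 23 (3S,3aR,4S,6R,7R,7aS)-6-ethenyl-3,6-dimethyl-2-oxo-7-(prop-1-en-2-yl)-4-(4,4,5,5-tetramethyl-1,3,2-dioxaborolan-2-yl)octahydro-1-benzofuran-3-yl (2Z)-2-methylbut-2-enoate, via hydroxy ester 22 (not isolated)
Conditions: Zn dust (activated), AcOH, THF, 45 °C; then PPTS, toluene, 70 °C
Reagents that add atoms: none
Why: Boord-type reductive elimination of the β-bromo ether (zinc insertion at C2, loss of the C1–O bond) restores the vinyl group and frees O6–H, which closes the cis-fused γ-lactone on the methyl ester; lactonizing before the boron is oxidized keeps the angelate away from the later C8 hydroxyl, so acyl migration is not possible.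

Step 14
Reactants: 23
Product: 24 (3S,3aR,4S,6R,7R,7aS)-6-ethenyl-4-hydroxy-3,6-dimethyl-2-oxo-7-(prop-1-en-2-yl)octahydro-1-benzofuran-3-yl (2Z)-2-methylbut-2-enoate
Conditions: NaBO3·4H2O, THF/H2O, 0 °C → rt
Reagents that add atoms: sodium perborate, [Na+].[Na+].O[B-]1(O)OO[B-](O)(O)OO1
Why: Oxidation of the secondary alkyl boronate by perborate; the 1,2-shift of carbon from boron to oxygen occurs with retention, so the C8 hydroxyl takes the position set in step 12.

Step 15
Reactants: 24
Product: 25 (3S,3aR,4S,6R,7R,7aS)-4-(acetyloxy)-6-ethenyl-3,6-dimethyl-2-oxo-7-(prop-1-en-2-yl)octahydro-1-benzofuran-3-yl (2Z)-2-methylbut-2-enoate (CNP0140071.1)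
Conditions: Ac2O, pyridine, DMAP (cat.), CH2Cl2, 0 °C → rt
Reagents that add atoms: acetic anhydride, CC(=O)OC(C)=O
Why: Acetylation of the equatorial secondary alcohol; the tertiary C11 oxygen already carries the angelate, so no selectivity issue arises.

**Compound list**
1 | 2-methyl-2-vinyloxirane | C=CC1(C)CO1 | starting material
2 | 3-methylbut-3-enoic acid | C=C(C)CC(=O)O | starting material
3 | (2E)-4-hydroxy-3-methylbut-2-en-1-yl 3-methylbut-3-enoate | C=C(C)CC(=O)OC/C=C(/CO)C | intermediate
4 | (2E)-4-[(tert-butyldimethylsilyl)oxy]-3-methylbut-2-en-1-yl 3-methylbut-3-enoate | C=C(C)CC(=O)OC/C=C(/CO[Si](C)(C)C(C)(C)C)C | intermediate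
5 | (2R,3R)-3-{[(tert-butyldimethylsilyl)oxy]methyl}-3-methyl-2-(prop-1-en-2-yl)pent-4-enoic acid | C=C[C@@](C)(CO[Si](C)(C)C(C)(C)C)[C@@H](C(=C)C)C(=O)O | intermediate
6 | (3R,4R,5S)-4-{[(tert-butyldimethylsilyl)oxy]methyl}-5-(iodomethyl)-4-methyl-3-(prop-1-en-2-yl)oxolan-2-one | O=C1O[C@H](CI)[C@@](C)(CO[Si](C)(C)C(C)(C)C)[C@H]1C(=C)C | intermediate
7 | (3R,4R,5S)-4-(hydroxymethyl)-5-(iodomethyl)-4-methyl-3-(prop-1-en-2-yl)oxolan-2-one | O=C1O[C@H](CI)[C@@](C)(CO)[C@H]1C(=C)C | intermediate
8 | (3R,4S,5S)-4,5-bis(iodomethyl)-4-methyl-3-(prop-1-en-2-yl)oxolan-2-one | O=C1O[C@H](CI)[C@@](C)(CI)[C@H]1C(=C)C | intermediate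
9 | (3R,4S,5S)-5-(bromomethyl)-4-(iodomethyl)-4-methyl-3-(prop-1-en-2-yl)oxolan-2-one | O=C1O[C@H](CBr)[C@@](C)(CI)[C@H]1C(=C)C | intermediate
10 | (3R,4S,5S)-5-(bromomethyl)-4-(iodomethyl)-4-methyl-3-(prop-1-en-2-yl)oxolan-2-ol (lactol, both anomers) | OC1O[C@H](CBr)[C@@](C)(CI)[C@H]1C(=C)C | intermediate
11 | (2S,3S,4R)-2-(bromomethyl)-3-(iodomethyl)-5-methoxy-3-methyl-4-(prop-1-en-2-yl)oxolane (both anomers) | COC1O[C@H](CBr)[C@@](C)(CI)[C@H]1C(=C)C | intermediate
12 | methyl pyruvate | CC(=O)C(=O)OC | starting material
13 | ethynyltrimethylsilane | C#C[Si](C)(C)C | starting material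
14 | methyl (2S)-2-hydroxy-2-methyl-4-(trimethylsilyl)but-3-ynoate | C[Si](C)(C)C#C[C@](C)(O)C(=O)OC | intermediate
15 | methyl (2S)-2-hydroxy-2-methylbut-3-ynoate | C#C[C@](C)(O)C(=O)OC | intermediate
16 | angelic anhydride, (2Z)-2-methylbut-2-enoic anhydride | C/C=C(/C)C(=O)OC(=O)/C(C)=C\C | starting material
17 | methyl (2S)-2-methyl-2-{[(2Z)-2-methylbut-2-enoyl]oxy}but-3-ynoate | C#C[C@](C)(OC(=O)/C(C)=C\C)C(=O)OC | intermediate
18 | methyl (2S,3E)-2-methyl-2-{[(2Z)-2-methylbut-2-enoyl]oxy}-4-(4,4,5,5-tetramethyl-1,3,2-dioxaborolan-2-yl)but-3-enoate | CC1(C)OB(/C=C/[C@](C)(OC(=O)/C(C)=C\C)C(=O)OC)OC1(C)C | intermediate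
19 | alkyllithium from 11 (lithium in place of iodine at C9) | COC1O[C@H](CBr)[C@@](C)(C[Li])[C@H]1C(=C)C | intermediate
20 | lithium alkenyl(alkyl)pinacolatoborate from 19 and 18 | [Li+].COC1O[C@H](CBr)[C@@](C)(C[B-]2(/C=C/[C@](C)(OC(=O)/C(C)=C\C)C(=O)OC)OC(C)(C)C(C)(C)O2)[C@H]1C(=C)C | intermediate
21 | bicyclic boronate: methyl (2S)-2-[7-(bromomethyl)-1-methyl-8-(prop-1-en-2-yl)-3-(pinacolboryl)-6-oxabicyclo[3.2.1]octan-4-yl]-2-(angeloyloxy)propanoate, ring configuration as in 25 | BrC[C@@H]3[C@@]1(C)C[C@H](B4OC(C)(C)C(C)(C)O4)[C@@H]([C@](C)(OC(=O)/C(C)=C\C)C(=O)OC)[C@@H](O3)[C@@H]1C(=C)C | intermediate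
22 | ring-opened hydroxy ester boronate (vinyl at C10, free C6–OH, methyl ester, boron at C8) | C=C[C@@]1(C)C[C@H](B4OC(C)(C)C(C)(C)O4)[C@@H]([C@](C)(OC(=O)/C(C)=C\C)C(=O)OC)[C@@H](O)[C@@H]1C(=C)C | intermediate
23 | lactone boronate: 25 with pinacolboryl in place of the acetoxy group at C8, same configuration | C=C[C@@]1(C)C[C@H](B3OC(C)(C)C(C)(C)O3)[C@@H]2[C@@H](OC(=O)[C@@]2(C)OC(=O)/C(C)=C\C)[C@@H]1C(=C)C | intermediate
24 | 8-hydroxy lactone: (3S,3aR,4S,6R,7R,7aS)-6-ethenyl-4-hydroxy-3,6-dimethyl-2-oxo-7-(prop-1-en-2-yl)octahydro-1-benzofuran-3-yl (2Z)-2-methylbut-2-enoate | C=C[C@@]1(C)C[C@H](O)[C@@H]2[C@@H](OC(=O)[C@@]2(C)OC(=O)/C(C)=C\C)[C@@H]1C(=C)C | intermediate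
25 | CNP0140071.1: (3S,3aR,4S,6R,7R,7aS)-4-(acetyloxy)-6-ethenyl-3,6-dimethyl-2-oxo-7-(prop-1-en-2-yl)octahydro-1-benzofuran-3-yl (2Z)-2-methylbut-2-enoate | C=C[C@@]1(C)C[C@H](OC(C)=O)[C@@H]2[C@@H](OC(=O)[C@@]2(C)OC(=O)/C(C)=C\C)[C@@H]1C(=C)C | target

**Summary**
Total steps: 15. Longest linear sequence: 12 (steps 1–8 and 12–15); steps 9–11 make fragment B.

Steps most likely to fail:

Step 12 (proposed method). The seven-membered closure may lose to proton loss from the oxocarbenium ion, to ipso transfer of the alkenyl group or to protodeboronation, or the shift may not take place on the face that the ring demands. The fallback uses known reactions only and runs from 11 and 18 to 25. Perborate oxidation of 18 gives the aldehyde methyl (2S)-2-methyl-2-(angeloyloxy)-4-oxobutanoate F1. Alkyllithium 19 (from 11, t-BuLi), transmetalated with CeCl3, adds to it and gives the C8 carbinol F2 as a mixture of epimers, so the C8–C9 bond is made first. Dess–Martin oxidation gives the ketone F3. Me3SiOTf with Et3N forms the silyl enol ethers reversibly and ionizes the acetal; only the C7 enol ether can close (intramolecular Mukaiyama-type addition to the oxocarbenium ion, six-membered ring), giving the bicyclic ketone F4 with the C11 group equatorial after equilibration at C7. NaBH4 should attack C8 from the face away from the oxygen bridge and give the axial alcohol F5. Mitsunobu reaction with AcOH (PPh3, DIAD) inverts it to the bicyclic acetate F6, and Zn/AcOH then PPTS, as in step 13, gives 25.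

Step 3. The boron enolate may form with the wrong geometry, or the β,γ-unsaturated ester may conjugate before enolization, which would erode diastereo- and enantiocontrol. The fallback runs from 4 back to 5. The achiral Ireland–Claisen rearrangement (LiN(i-Pr)2, Me3SiCl, THF, −78 °C → rt; same chair, same relative configuration) gives the racemic acid, that is 5 together with its enantiomer, the (2S,3S)-acid F7. Crystallization with 1-phenylethylamine (whichever enantiomer gives the less soluble salt of 5) gives the 1-phenylethylammonium salt of 5 F8, and acidification returns 5.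

Step 4. The iodonium ion may be captured at the isopropenyl alkene (β-lactone or allylic iodide) instead of at the vinyl group, or C1 may form without control. The fallback runs from 5 to 11 without a lactone. LiAlH4 reduces 5 to the primary alcohol F9, and Dess–Martin oxidation gives the aldehyde F10. I2/NaHCO3 in MeOH closes the hemiacetal oxygen onto the vinyl group (5-exo iodoetherification) and gives the silylated iodo methyl acetal F11. HF·pyridine gives the hydroxy iodo acetal F12, PPh3/I2/imidazole gives the bis-iodo acetal F13, and LiBr exchanges the non-neopentyl iodide to give 11.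

**Further compounds**
F1 | step 12 | methyl (2S)-2-methyl-2-{[(2Z)-2-methylbut-2-enoyl]oxy}-4-oxobutanoate | O=CC[C@](C)(OC(=O)/C(C)=C\C)C(=O)OC
F2 | step 12 | C8 carbinol from 19 and F1 (C8 epimers) | COC1O[C@H](CBr)[C@@](C)(CC(O)C[C@](C)(OC(=O)/C(C)=C\C)C(=O)OC)[C@H]1C(=C)C
F3 | step 12 | C8 ketone | COC1O[C@H](CBr)[C@@](C)(CC(=O)C[C@](C)(OC(=O)/C(C)=C\C)C(=O)OC)[C@H]1C(=C)C
F4 | step 12 | bicyclic ketone (6-oxabicyclo[3.2.1]octan-3-one, C8 carbonyl) | BrC[C@@H]3[C@@]1(C)CC(=O)[C@@H]([C@](C)(OC(=O)/C(C)=C\C)C(=O)OC)[C@@H](O3)[C@@H]1C(=C)C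
F5 | step 12 | bicyclic axial alcohol (C8 epimer of the alcohol corresponding to 21) | BrC[C@@H]3[C@@]1(C)C[C@@H](O)[C@@H]([C@](C)(OC(=O)/C(C)=C\C)C(=O)OC)[C@@H](O3)[C@@H]1C(=C)C
F6 | step 12 | bicyclic acetate (acetoxy in place of boron in 21) | BrC[C@@H]3[C@@]1(C)C[C@H](OC(C)=O)[C@@H]([C@](C)(OC(=O)/C(C)=C\C)C(=O)OC)[C@@H](O3)[C@@H]1C(=C)C
F7 | step 3 | (2S,3S)-3-{[(tert-butyldimethylsilyl)oxy]methyl}-3-methyl-2-(prop-1-en-2-yl)pent-4-enoic acid (enantiomer of 5, formed with 5 as the racemate) | C=C[C@](C)(CO[Si](C)(C)C(C)(C)C)[C@H](C(=C)C)C(=O)O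
F8 | step 3 | 1-phenylethylammonium salt of 5 (one amine enantiomer, its stereocentre left unspecified in the SMILES) | C=C[C@@](C)(CO[Si](C)(C)C(C)(C)C)[C@@H](C(=C)C)C(=O)[O-].CC([NH3+])c1ccccc1
F9 | step 4 | (2R,3R)-3-{[(tert-butyldimethylsilyl)oxy]methyl}-3-methyl-2-(prop-1-en-2-yl)pent-4-en-1-ol | C=C[C@@](C)(CO[Si](C)(C)C(C)(C)C)[C@@H](C(=C)C)CO
F10 | step 4 | (2R,3R)-3-{[(tert-butyldimethylsilyl)oxy]methyl}-3-methyl-2-(prop-1-en-2-yl)pent-4-enal | C=C[C@@](C)(CO[Si](C)(C)C(C)(C)C)[C@@H](C(=C)C)C=O
F11 | step 4 | silylated iodo methyl acetal (2-(iodomethyl)-5-methoxyoxolane with the silyloxymethyl arm) | COC1O[C@H](CI)[C@@](C)(CO[Si](C)(C)C(C)(C)C)[C@H]1C(=C)C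
F12 | step 4 | hydroxy iodo methyl acetal | COC1O[C@H](CI)[C@@](C)(CO)[C@H]1C(=C)C
F13 | step 4 | bis-iodo methyl acetal | COC1O[C@H](CI)[C@@](C)(CI)[C@H]1C(=C)C
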